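**Plan**
- Retrosynthesis first cuts the aryl ester bond between the ring A carbonyl and O-3 of ring B. Ring B is then cut at C1–CO2H and C6–propyl in one operation, and ring A at the bond to its carboxyl carbon (a formyl group placed on 5-propylresorcinol).
- Enabling feature: in ring B the propyl on C6 and the carboxyl on C1 are neighbours, and the carboxyl sits beside O-2 of the contiguous C2/C3/C4 oxygen array. This is the pattern left by carbometalation of a 3-alkoxyaryne followed by capture of CO2.
- Forward: both benzene rings are bought and no ring is formed. Ring B is dressed first (4-bromo-2,6-dimethoxyphenol → symmetrical bromide 6 → aryne three-component coupling → phenol 14), and ring A acid 20 is made from 5-propylresorcinol. The two are joined by O-acylation and all MOM groups are removed last.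
- Stereochemistry: the target is achiral and no stereocentre is set. Only regiochemistry has to be controlled, by the mirror symmetry of 6 and by the MOM ether beside the aryne.

Key step: step 6

Remark: salts that arise by simple deprotonation of a numbered compound (phenoxides, carboxylates) are not numbered separately.

**Ring B**

Step 1
Reactants: 1 4-bromo-2,6-dimethoxyphenol
Product: 2 4-bromo-2,6-dimethoxyphenyl 4-methylbenzenesulfonate
Conditions: TsCl, Et3N, DMAP (cat.), CH2Cl2, 0 °C → rt
Reagents that add atoms: 4-methylbenzenesulfonyl chloride, Cc1ccc(cc1)S(=O)(=O)Cl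
Why: O-sulfonylation of the phenol puts on the central oxygen a group that survives boron tribromide and, unlike an acyl group, should not shift to a neighbouring oxygen.

Step 2
Reactants: 2 4-bromo-2,6-dimethoxyphenyl 4-methylbenzenesulfonate
Product: 3 4-bromo-2,6-dihydroxyphenyl 4-methylbenzenesulfonate
Conditions: BBr3 (3 equiv), CH2Cl2, −78 °C → rt; then H2O
Reagents that add atoms: none
Why: Lewis-acid cleavage of aryl methyl ethers (BBr3 demethylation) should free the two flanking hydroxyls, while the aryl sulfonate and the aryl bromide are inert to the reagent.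

Step 3
Reactants: 3 4-bromo-2,6-dihydroxyphenyl 4-methylbenzenesulfonate
Product: 4 4-bromo-2,6-bis(methoxymethoxy)phenyl 4-methylbenzenesulfonate
Conditions: MOMCl, iPr2NEt, CH2Cl2, 0 °C → rt
Reagents that add atoms: chloromethyl methyl ether, COCCl
Why: O-alkylation of both phenols with the chloromethyl ether under amine base (acetal-type Williamson etherification) should install the two MOM ethers that later direct the metalation and the aryne addition.

Step 4
Reactants: 4 4-bromo-2,6-bis(methoxymethoxy)phenyl 4-methylbenzenesulfonate
Product: 5 4-bromo-2,6-bis(methoxymethoxy)phenol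
Conditions: KOH (aq), 1,4-dioxane, 90 °C, under N2; then NaH2PO4 (aq) to pH 6
Reagents that add atoms: none
Why: Alkaline hydrolysis of the aryl sulfonate by hydroxide attack at sulfur should release the central phenol, and MOM acetals and the aryl bromide are stable to aqueous base.

Step 5
Reactants: 5 4-bromo-2,6-bis(methoxymethoxy)phenol
Product: 6 2-(benzyloxy)-5-bromo-1,3-bis(methoxymethoxy)benzene
Conditions: BnBr, K2CO3, DMF, rt → 50 °C
Reagents that add atoms: benzyl bromide, BrCc1ccccc1
Why: Williamson etherification of the 2,6-disubstituted phenoxide should give a benzyl ether that is orthogonal to the MOM groups, so the central oxygen can later be unmasked alone.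

Step 6
Reactants: 6 2-(benzyloxy)-5-bromo-1,3-bis(methoxymethoxy)benzene; 7 propylmagnesium chloride; 8 carbon dioxide
Product: 12 3-(benzyloxy)-2,4-bis(methoxymethoxy)-6-propylbenzoic acid, via aryllithium 9 (not isolated), via aryne 10 (not isolated), via arylmagnesium chloride 11 (not isolated)
Conditions: lithium 2,2,6,6-tetramethylpiperidide (LiTMP, 1.3 equiv), THF, −78 °C; n-PrMgCl (3 equiv), −78 → 40 °C; CO2 (gas), −20 °C → rt; aq. citric acid (pH 4)
Reagents that add atoms: none
Why: LiTMP should remove one of the two equivalent ring hydrogens, each flanked by bromine and a MOM ether, to give aryllithium 9, and loss of bromide from 9 (or from its magnesium counterpart after exchange with the Grignard reagent, on warming) unveils the 3,4,5-trioxygenated aryne 10. Propylmagnesium chloride then adds across the strained triple bond at the carbon remote from the MOM ether (carbomagnesiation), so the carbon–magnesium bond of 11 lies ortho to that oxygen, where it is stabilised inductively and by chelation, and CO2 carboxylates exactly this position. The closest known reaction type is the amide-base generation of 3-alkoxyarynes from 3-alkoxyaryl halides followed by organometallic addition and CO2 quench to give 6-alkyl-2-alkoxybenzoic acids. No ring is closed and no stereocentre is created. The selectivity needed is regiochemical: the mirror symmetry of 6 makes the aryne unique, the MOM ether next to the triple bond sends the propyl group to the distal carbon, the hindered amide neither exchanges bromine nor adds readily to the aryne, and the benzyl ether has no ring hydrogen beside it and is remote from the metalation site.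

Step 7
Reactants: 12 3-(benzyloxy)-2,4-bis(methoxymethoxy)-6-propylbenzoic acid
Product: 13 methoxymethyl 3-(benzyloxy)-2,4-bis(methoxymethoxy)-6-propylbenzoate
Conditions: MOMCl, iPr2NEt, CH2Cl2, 0 °C
Reagents that add atoms: chloromethyl methyl ether, COCCl
Why: Esterification by O-alkylation of the carboxylate is insensitive to the two ortho substituents that shield the carbonyl, and it gives an ester that falls together with the MOM ethers at the end.

Step 8
Reactants: 13 methoxymethyl 3-(benzyloxy)-2,4-bis(methoxymethoxy)-6-propylbenzoate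
Product: 14 methoxymethyl 3-hydroxy-2,4-bis(methoxymethoxy)-6-propylbenzoate
Conditions: H2 (1 atm), 10% Pd/C, EtOAc, rt
Reagents that add atoms: none
Why: Catalytic hydrogenolysis should cleave only the benzyl aryl ether, because neither the MOM ethers nor the MOM ester has a benzylic C–O bond, and it leaves O-3 as the single free hydroxyl.

**Ring A**

Step 9
Reactants: 15 5-propylbenzene-1,3-diol
Product: 17 2,4-dihydroxy-6-propylbenzaldehyde, via iminium chloride 16 (not isolated)
Conditions: POCl3, DMF, 0 °C → rt; then H2O, 50 °C
Reagents that add atoms: N,N-dimethylformamide, CN(C)C=O; water, O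
Why: Vilsmeier–Haack formylation of 5-alkylresorcinols is expected to go para to one hydroxyl and ortho to the other, as it does for the methyl and pentyl homologues, and hydrolysis of the iminium salt gives the aldehyde.

Step 10
Reactants: 17 2,4-dihydroxy-6-propylbenzaldehyde
Product: 18 2-hydroxy-4-(methoxymethoxy)-6-propylbenzaldehyde
Conditions: MOMCl (1.1 equiv), iPr2NEt, CH2Cl2, 0 °C
Reagents that add atoms: chloromethyl methyl ether, COCCl
Why: Selective O-alkylation should occur at the hydroxyl para to the aldehyde, since the ortho hydroxyl is held in a hydrogen bond to the carbonyl and is much less nucleophilic.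

Step 11
Reactants: 18 2-hydroxy-4-(methoxymethoxy)-6-propylbenzaldehyde
Product: 19 2-methoxy-4-(methoxymethoxy)-6-propylbenzaldehyde
Conditions: MeI, K2CO3, DMF, 40 °C
Reagents that add atoms: iodomethane, CI
Why: Williamson methylation in a dipolar aprotic solvent should alkylate the remaining chelated phenol and so place the methyl ether on the oxygen ortho to the future carboxyl.

Step 12
Reactants: 19 2-methoxy-4-(methoxymethoxy)-6-propylbenzaldehyde
Product: 20 2-methoxy-4-(methoxymethoxy)-6-propylbenzoic acid
Conditions: NaClO2, NaH2PO4, 2-methyl-2-butene (excess), t-BuOH/H2O, 0 °C → rt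
Reagents that add atoms: sodium chlorite, [Na+].[O-]Cl=O
Why: Pinnick oxidation should convert the hindered aldehyde into the acid at about pH 4, which the MOM ether tolerates, while the alkene scavenges hypochlorous acid before it can chlorinate the electron-rich ring.

**Union and deprotection**

Step 13
Reactants: 20 2-methoxy-4-(methoxymethoxy)-6-propylbenzoic acid; 14 methoxymethyl 3-hydroxy-2,4-bis(methoxymethoxy)-6-propylbenzoate
Product: 22 methoxymethyl 3-{[2-methoxy-4-(methoxymethoxy)-6-propylbenzoyl]oxy}-2,4-bis(methoxymethoxy)-6-propylbenzoate, via acid chloride 21 (not isolated)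
Conditions: 20, 1-chloro-N,N,2-trimethylprop-1-en-1-amine, CH2Cl2, 0 °C → rt; then 14, NaH, THF, 0 → 40 °C
Reagents that add atoms: none
Why: The α-chloroenamine should turn the acid into its chloride without releasing acid, so the MOM ether survives, and O-acylation of the sodium phenoxide of 14 by this acid chloride then forms the depside ester at the only free hydroxyl.

Step 14
Reactants: 22 methoxymethyl 3-{[2-methoxy-4-(methoxymethoxy)-6-propylbenzoyl]oxy}-2,4-bis(methoxymethoxy)-6-propylbenzoate
Product: 23 2,4-dihydroxy-3-[(4-hydroxy-2-methoxy-6-propylbenzoyl)oxy]-6-propylbenzoic acid (CNP0482898.0)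
Conditions: HCl (1.25 M in MeOH), THF, 0 °C → rt
Reagents that add atoms: none
Why: Acid-catalysed acetal exchange with methanol should remove the three MOM ethers and the MOM ester as dimethoxymethane, while the doubly ortho-substituted aryl ester and the equally shielded carboxylic acid resist methanolysis and Fischer esterification.

**Compound list**

1 | 4-bromo-2,6-dimethoxyphenol | COc1cc(Br)cc(OC)c1O | starting material
2 | 4-bromo-2,6-dimethoxyphenyl 4-methylbenzenesulfonate | COc1cc(Br)cc(OC)c1OS(=O)(=O)c1ccc(C)cc1 | intermediate
3 | 4-bromo-2,6-dihydroxyphenyl 4-methylbenzenesulfonate | Oc1cc(Br)cc(O)c1OS(=O)(=O)c1ccc(C)cc1 | intermediate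
4 | 4-bromo-2,6-bis(methoxymethoxy)phenyl 4-methylbenzenesulfonate | COCOc1cc(Br)cc(OCOC)c1OS(=O)(=O)c1ccc(C)cc1 | intermediate
5 | 4-bromo-2,6-bis(methoxymethoxy)phenol | COCOc1cc(Br)cc(OCOC)c1O | intermediate
6 | 2-(benzyloxy)-5-bromo-1,3-bis(methoxymethoxy)benzene | COCOc1cc(Br)cc(OCOC)c1OCc1ccccc1 | intermediate
7 | propylmagnesium chloride | CCC[Mg]Cl | starting material
8 | carbon dioxide | O=C=O | starting material
9 | [3-(benzyloxy)-6-bromo-2,4-bis(methoxymethoxy)phenyl]lithium | [Li]c1c(Br)cc(OCOC)c(OCc2ccccc2)c1OCOC | intermediate
10 | 4-(benzyloxy)-3,5-bis(methoxymethoxy)-1,2-didehydrobenzene (aryne) | COCOC1=CC#CC(OCOC)=C1OCc1ccccc1 | intermediate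
11 | [3-(benzyloxy)-2,4-bis(methoxymethoxy)-6-propylphenyl]magnesium chloride | CCCc1cc(OCOC)c(OCc2ccccc2)c(OCOC)c1[Mg]Cl | intermediate
12 | 3-(benzyloxy)-2,4-bis(methoxymethoxy)-6-propylbenzoic acid | CCCc1cc(OCOC)c(OCc2ccccc2)c(OCOC)c1C(=O)O | intermediate
13 | methoxymethyl 3-(benzyloxy)-2,4-bis(methoxymethoxy)-6-propylbenzoate | CCCc1cc(OCOC)c(OCc2ccccc2)c(OCOC)c1C(=O)OCOC | intermediate
14 | methoxymethyl 3-hydroxy-2,4-bis(methoxymethoxy)-6-propylbenzoate | CCCc1cc(OCOC)c(O)c(OCOC)c1C(=O)OCOC | intermediate
15 | 5-propylbenzene-1,3-diol | CCCc1cc(O)cc(O)c1 | starting material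
16 | N-[(2,4-dihydroxy-6-propylphenyl)methylidene]-N-methylmethanaminium chloride | CCCc1cc(O)cc(O)c1C=[N+](C)C.[Cl-] | intermediate
17 | 2,4-dihydroxy-6-propylbenzaldehyde | CCCc1cc(O)cc(O)c1C=O | intermediate
18 | 2-hydroxy-4-(methoxymethoxy)-6-propylbenzaldehyde | CCCc1cc(OCOC)cc(O)c1C=O | intermediate
19 | 2-methoxy-4-(methoxymethoxy)-6-propylbenzaldehyde | CCCc1cc(OCOC)cc(OC)c1C=O | intermediate
20 | 2-methoxy-4-(methoxymethoxy)-6-propylbenzoic acid | CCCc1cc(OCOC)cc(OC)c1C(=O)O | intermediate
21 | 2-methoxy-4-(methoxymethoxy)-6-propylbenzoyl chloride | CCCc1cc(OCOC)cc(OC)c1C(=O)Cl | intermediate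
22 | methoxymethyl 3-{[2-methoxy-4-(methoxymethoxy)-6-propylbenzoyl]oxy}-2,4-bis(methoxymethoxy)-6-propylbenzoate | CCCc1cc(OCOC)cc(OC)c1C(=O)Oc1c(OCOC)cc(CCC)c(C(=O)OCOC)c1OCOC | intermediate
23 | 2,4-dihydroxy-3-[(4-hydroxy-2-methoxy-6-propylbenzoyl)oxy]-6-propylbenzoic acid | CCCc1cc(O)cc(OC)c1C(=O)Oc1c(O)cc(CCC)c(C(=O)O)c1O | target

**Summary**

Total step count: 14. Longest linear sequence: 10 steps (steps 1–8, 13 and 14, from 4-bromo-2,6-dimethoxyphenol). The ring A branch (steps 9–12) joins at step 13.

Steps most likely to fail:

1. Step 6. After lithium–magnesium exchange the ortho-metalated bromide may lose bromide only slowly, so the aryne could be consumed by aryl-metal species or by the amide instead of by the propyl nucleophile. Deprotonation of the benzyl ether with rearrangement is a further drain. The fallback sets out from 6 and makes the same two bonds one after the other, without an aryne. Negishi coupling with n-PrZnBr (PdCl2(dppf), THF, 50 °C) should give 2-(benzyloxy)-1,3-bis(methoxymethoxy)-5-propylbenzene F1. NBS (MeCN, 0 °C) should then brominate one of its two equivalent ring positions, each ortho and para to a MOM ether, to give 2-(benzyloxy)-4-bromo-1,3-bis(methoxymethoxy)-5-propylbenzene F2. Bromine–lithium exchange (n-BuLi, THF, −78 °C) and CO2 then come back to the route at 12.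

2. Step 13. Acyl transfer between a phenoxide flanked by two MOM ethers and an aroyl chloride with two ortho substituents may be slower than decomposition of the acid chloride. The fallback sets out from 20 and 14 and changes both partners to isolable, neutral forms. Cyanuric fluoride and pyridine (CH2Cl2, 0 °C) should convert 20 into 2-methoxy-4-(methoxymethoxy)-6-propylbenzoyl fluoride F3. Me3SiCl and Et3N should convert 14 into methoxymethyl 2,4-bis(methoxymethoxy)-6-propyl-3-[(trimethylsilyl)oxy]benzoate F4. A catalytic amount of anhydrous Bu4NF (MeCN, rt → 50 °C) should then join F3 and F4 through a free phenoxide and the small acyl fluoride, coming back to the route at 22.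

3. Step 14. While the last MOM ethers are being cleaved, the liberated 2,4-dihydroxybenzoic acid may lose carbon dioxide, or the aryl ester may be methanolysed or migrate. The fallback sets out from 12 and keeps the carboxyl masked during the acid treatment, so that the last step is a neutral hydrogenolysis.
   - Hydrogenolysis of 12 (H2, 10% Pd/C, EtOAc) should give 3-hydroxy-2,4-bis(methoxymethoxy)-6-propylbenzoic acid F5.
   - Selective alkylation of its carboxylate (BnBr, KHCO3, DMF, rt) should give benzyl 3-hydroxy-2,4-bis(methoxymethoxy)-6-propylbenzoate F6.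
   - Acylation with acid chloride 21 as in step 13 should give benzyl 3-{[2-methoxy-4-(methoxymethoxy)-6-propylbenzoyl]oxy}-2,4-bis(methoxymethoxy)-6-propylbenzoate F7.
   - HCl in MeOH/THF should remove the MOM ethers from the stable ester to give benzyl 2,4-dihydroxy-3-[(4-hydroxy-2-methoxy-6-propylbenzoyl)oxy]-6-propylbenzoate F8.
   - Hydrogenolysis of the benzyl ester (H2, 10% Pd/C, EtOAc) then comes back to the route at 23.

**Further compounds**

F1 | step 6 | 2-(benzyloxy)-1,3-bis(methoxymethoxy)-5-propylbenzene | CCCc1cc(OCOC)c(OCc2ccccc2)c(OCOC)c1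
F2 | step 6 | 2-(benzyloxy)-4-bromo-1,3-bis(methoxymethoxy)-5-propylbenzene | CCCc1cc(OCOC)c(OCc2ccccc2)c(OCOC)c1Br
F3 | step 13 | 2-methoxy-4-(methoxymethoxy)-6-propylbenzoyl fluoride | CCCc1cc(OCOC)cc(OC)c1C(F)=O
F4 | step 13 | methoxymethyl 2,4-bis(methoxymethoxy)-6-propyl-3-[(trimethylsilyl)oxy]benzoate | CCCc1cc(OCOC)c(O[Si](C)(C)C)c(OCOC)c1C(=O)OCOC
F5 | step 14 | 3-hydroxy-2,4-bis(methoxymethoxy)-6-propylbenzoic acid | CCCc1cc(OCOC)c(O)c(OCOC)c1C(=O)O
F6 | step 14 | benzyl 3-hydroxy-2,4-bis(methoxymethoxy)-6-propylbenzoate | CCCc1cc(OCOC)c(O)c(OCOC)c1C(=O)OCc1ccccc1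
F7 | step 14 | benzyl 3-{[2-methoxy-4-(methoxymethoxy)-6-propylbenzoyl]oxy}-2,4-bis(methoxymethoxy)-6-propylbenzoate | CCCc1cc(OCOC)cc(OC)c1C(=O)Oc1c(OCOC)cc(CCC)c(C(=O)OCc2ccccc2)c1OCOC
F8 | step 14 | benzyl 2,4-dihydroxy-3-[(4-hydroxy-2-methoxy-6-propylbenzoyl)oxy]-6-propylbenzoate | CCCc1cc(O)cc(OC)c1C(=O)Oc1c(O)cc(CCC)c(C(=O)OCc2ccccc2)c1O
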